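**Retrosynthetic overview**
1. Target 13 ⇐ O‑acetylation of epoxy alcohol 12 ⇐ key C–O step (new): one‑pot aerobic allylic C–H hydroperoxidation with 1,3‑transposition, then Ti‑mediated oxygen transfer, on Δ9‑alkene 10. This forms the C10–O, C8–O and C9–O bonds and sets C8, C9 and C10.
2. 10 ⇐ acylation of 6‑OH and isopropyl addition to the C4 ketone of hydroazulenone 8 (sets C4).
3. 8 ⇐ ring‑closing metathesis (C9=C10) of diene 7 ⇐ protodesilylation of 6.
4. 6 ⇐ three‑component Cu‑catalysed asymmetric conjugate addition/aldol of enone 1, the vinylalane from alkyne 2, and aldehyde 3 (C1–C10 and C5–C6 bonds; sets C1, C5, C6).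
5. Ring order: cyclopentane (present in 1) → cycloheptene (RCM) → oxirane (last).

Assumption: racemic 3 is used, so 6–10 are 1:1 mixtures at the methyl‑bearing carbon C8 (no descriptor in their SMILES), which becomes sp2 in step 6; ring atoms carry daucane numbers (C1 = ring‑fusion carbon with the angular methyl, C2/C3 = CH2, C4 = carbinol carbon with i‑Pr, C5 = ring‑fusion CH, C6–C10 = rest of the seven‑membered ring, C8 bears methyl), β = face of the angular methyl, α = opposite face.

**Step 1**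
Reactants: 1 3-methylcyclopent-2-en-1-one; 2 ethynyltrimethylsilane; 3 rac-3-methylpent-4-enal
Product: 6 (2S,3S)-2-[(1S)-1-hydroxy-3-methylpent-4-en-1-yl]-3-methyl-3-[1-(trimethylsilyl)ethenyl]cyclopentan-1-one, via silylvinylalane 4 (not isolated), via aluminium enolate 5 (not isolated)
Conditions: 2, DIBAL‑H, hexanes–THF, 55 °C; then 1, Cu(OTf)2 (5 mol %), chiral sulfonate‑NHC–Ag complex (2.5 mol %, antipode giving 3S), THF, −78 → −30 °C; then 3, −78 → −40 °C; aq. Rochelle salt
Reagents that add atoms: none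
Why: Cu–NHC‑catalysed enantioselective conjugate addition of the α‑silylvinylalane sets the quaternary C1, and the regiodefined aluminium (E)‑enolate then undergoes a Zimmerman–Traxler aldol addition to 3 on the face anti to the bulky silylvinyl group, giving the 2,3‑trans ring relationship (C5) and the anti‑aldol carbinol (C6).

**Step 2**
Reactants: 6 (2S,3S)-2-[(1S)-1-hydroxy-3-methylpent-4-en-1-yl]-3-methyl-3-[1-(trimethylsilyl)ethenyl]cyclopentan-1-one
Product: 7 (2S,3R)-3-ethenyl-2-[(1S)-1-hydroxy-3-methylpent-4-en-1-yl]-3-methylcyclopentan-1-one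
Conditions: CF3CO2H (5 equiv), CH2Cl2, 0 → 22 °C; aq. NaHCO3
Reagents that add atoms: none
Why: Protodesilylation of the vinylsilane by ipso‑protonation to a β‑silyl‑stabilised cation and loss of silicon unmasks the vinyl group without touching a stereocentre.

**Step 3**
Reactants: 7 (2S,3R)-3-ethenyl-2-[(1S)-1-hydroxy-3-methylpent-4-en-1-yl]-3-methylcyclopentan-1-one
Product: 8 (3aR,8S,8aS)-8-hydroxy-3a,6-dimethyl-3,3a,6,7,8,8a-hexahydroazulen-1(2H)-one (trans‑fused; 6α‑hydroxy‑11,12,13‑trinor‑trans‑dauc‑9‑en‑4‑one)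
Conditions: Grubbs II (5 mol %), 1,4‑benzoquinone (10 mol %), CH2Cl2 (5 mM), 40 °C
Reagents that add atoms: none
Why: Ring‑closing metathesis of the two terminal alkenes, held trans on the cyclopentanone, closes the cis‑cycloheptene with loss of ethene and leaves the existing stereocentres untouched.

**Step 4**
Reactants: 8 (3aR,8S,8aS)-8-hydroxy-3a,6-dimethyl-3,3a,6,7,8,8a-hexahydroazulen-1(2H)-one
Product: 9 (1R,3aR,8S,8aS)-3a,6-dimethyl-1-(propan-2-yl)-1,2,3,3a,6,7,8,8a-octahydroazulene-1,8-diol (trans‑dauc‑9‑ene‑4β,6α‑diol)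
Conditions: i‑PrMgCl (3 equiv), LaCl3·2LiCl (1.1 equiv), THF, −30 → 0 °C; aq. NH4Cl
Reagents that add atoms: isopropylmagnesium chloride, CC(C)[Mg]Cl
Why: Lanthanum‑promoted Grignard 1,2‑addition (suppressing enolisation and β‑hydride reduction) occurs on the α face of the trans‑fused ketone, anti to the axial angular methyl and the C6 branch and on the side of the chelating 6‑alkoxide, giving 4β‑OH/4α‑i‑Pr (4R).

**Step 5**
Reactants: 9 (1R,3aR,8S,8aS)-3a,6-dimethyl-1-(propan-2-yl)-1,2,3,3a,6,7,8,8a-octahydroazulene-1,8-diol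
Product: 10 4β-hydroxy-trans-dauc-9-en-6α-yl 3-methylbutanoate
Conditions: (i‑BuCO)2O (1.5 equiv), Et3N, DMAP (10 mol %), CH2Cl2, 0 → 22 °C
Reagents that add atoms: 3-methylbutanoic (isovaleric) anhydride, CC(C)CC(=O)OC(=O)CC(C)C
Why: DMAP‑catalysed acylation esterifies only the secondary 6‑OH, since the tertiary 4‑OH is inert under these conditions.

**Step 6**
Reactants: 10 4β-hydroxy-trans-dauc-9-en-6α-yl 3-methylbutanoate
Product: 12 8α,9α-epoxy-4β,10α-dihydroxy-trans-daucan-6α-yl 3-methylbutanoate, via C10 hydroperoxide 11 (not isolated)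
Conditions: NHPI (20 mol %), V‑70 (5 mol %), O2 (1 atm), MeCN–PhCF3, 30 °C; then Ar, solvent switch to CH2Cl2, Ti(Oi‑Pr)4 (30 mol %), 4 Å MS, −20 → 0 °C
Reagents that add atoms: dioxygen, O=O
Why: Proposed new method: a stereoconvergent radical surrogate of the Schenck ene reaction telescoped with titanium oxygen transfer – the phthalimide‑N‑oxyl radical (O–H about 88 kcal/mol) can abstract only the single allylic hydrogen of 10 (tertiary C8–H, about 80 kcal/mol), so both C8 epimers give one planar C8–C9–C10 allyl radical; O2 adds reversibly, the tertiary C8 peroxyl fragments back while the secondary C10 peroxyl (which leaves the more substituted C8=C9 alkene) is reduced by NHPI, and the C10–O bond forms on the α face anti to the axial angular methyl on C1, which sets C10; Ti(Oi‑Pr)4 then delivers the distal peroxide oxygen of 11 to the alkene face syn to the C10 oxygen (Sharpless‑type titanium epoxy‑hydroxylation of allylic hydroperoxides), which sets C8 and C9; the closest known reactions are NHPI/O2 C–H hydroperoxidation and the singlet‑oxygen ene/Ti(Oi‑Pr)4 sequence, neither shown for a tertiary allylic C–H of a 1,2‑disubstituted cycloalkene with allylic transposition.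

**Step 7**
Reactants: 12 8α,9α-epoxy-4β,10α-dihydroxy-trans-daucan-6α-yl 3-methylbutanoate
Product: 13 10α-acetoxy-8α,9α-epoxy-4β-hydroxy-trans-daucan-6α-yl 3-methylbutanoate (CNP0137153.1)
Conditions: Ac2O, pyridine, DMAP (cat.), CH2Cl2, 22 °C
Reagents that add atoms: acetic anhydride, CC(=O)OC(C)=O
Why: DMAP‑catalysed acetylation of the secondary 10‑OH proceeds with retention at C10, while the tertiary 4‑OH and the epoxide are unaffected.

**Compound list**
1 | 3-methylcyclopent-2-en-1-one | CC1=CC(=O)CC1 | starting material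
2 | ethynyltrimethylsilane | C#C[Si](C)(C)C | starting material
3 | rac-3-methylpent-4-enal | C=CC(C)CC=O | starting material
4 | bis(2-methylpropyl)[1-(trimethylsilyl)ethenyl]alumane | C=C([Si](C)(C)C)[Al](CC(C)C)CC(C)C | intermediate
5 | diisobutylaluminium (3S)-3-methyl-3-[1-(trimethylsilyl)ethenyl]cyclopent-1-en-1-olate | CC(C)C[Al](CC(C)C)OC1=C[C@](C(=C)[Si](C)(C)C)(C)CC1 | intermediate
6 | (2S,3S)-2-[(1S)-1-hydroxy-3-methylpent-4-en-1-yl]-3-methyl-3-[1-(trimethylsilyl)ethenyl]cyclopentan-1-one (1:1 at side‑chain C3) | C=CC(C)C[C@H](O)[C@@H]1[C@](C(=C)[Si](C)(C)C)(C)CCC1=O | intermediate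
7 | (2S,3R)-3-ethenyl-2-[(1S)-1-hydroxy-3-methylpent-4-en-1-yl]-3-methylcyclopentan-1-one (1:1 at side‑chain C3) | C=CC(C)C[C@H](O)[C@@H]1[C@](C=C)(C)CCC1=O | intermediate
8 | (3aR,8S,8aS)-8-hydroxy-3a,6-dimethyl-3,3a,6,7,8,8a-hexahydroazulen-1(2H)-one (trans‑fused; 1:1 at C6 of the azulene = daucane C8) | C1=CC(C)C[C@H](O)[C@@H]2[C@]1(C)CCC2=O | intermediate
9 | (1R,3aR,8S,8aS)-3a,6-dimethyl-1-(propan-2-yl)-1,2,3,3a,6,7,8,8a-octahydroazulene-1,8-diol (trans‑dauc‑9‑ene‑4β,6α‑diol; 1:1 at C8) | C1=CC(C)C[C@H](O)[C@@H]2[C@]1(C)CC[C@@]2(O)C(C)C | intermediate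
10 | 4β-hydroxy-trans-dauc-9-en-6α-yl 3-methylbutanoate ((1R,4R,5S,6S); 1:1 at C8) | C1=CC(C)C[C@H](OC(=O)CC(C)C)[C@@H]2[C@]1(C)CC[C@@]2(O)C(C)C | intermediate
11 | 10α-hydroperoxy-4β-hydroxy-trans-dauc-8-en-6α-yl 3-methylbutanoate ((1S,4R,5S,6S,10R)) | OO[C@@H]1C=C(C)C[C@H](OC(=O)CC(C)C)[C@@H]2[C@]1(C)CC[C@@]2(O)C(C)C | intermediate
12 | 8α,9α-epoxy-4β,10α-dihydroxy-trans-daucan-6α-yl 3-methylbutanoate ((1S,4R,5S,6S,8R,9S,10S)) | O[C@@H]1[C@@H]2O[C@]2(C)C[C@H](OC(=O)CC(C)C)[C@@H]2[C@]1(C)CC[C@@]2(O)C(C)C | intermediate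
13 | 10α-acetoxy-8α,9α-epoxy-4β-hydroxy-trans-daucan-6α-yl 3-methylbutanoate ((1S,4R,5S,6S,8R,9S,10S)) | CC(=O)O[C@@H]1[C@@H]2O[C@]2(C)C[C@H](OC(=O)CC(C)C)[C@@H]2[C@]1(C)CC[C@@]2(O)C(C)C | target

**Totals and risks**
Total steps: 7. Longest linear sequence: 7 steps (from 1).

The three steps most likely to fail:

1) The new aerobic C–H epoxy‑hydroxylation (step 6). The risks are O2 capture at C8 instead of C10, incomplete α‑selectivity at C10 with the small O2 molecule, and over‑oxidation of 11 to the C10 enone. A ketone/reduction detour is not a good rescue, because hydride would also attack C10 from the α face and give the wrong 10β‑alcohol. The fallback uses known chemistry, sets out from 10 and returns at 12. Copper‑catalysed allylic C–H amin‑oxylation (CuCl cat., NHPI, PhI(OAc)2, MeCN, 60 °C) traps the same allyl radical with the bulky persistent PINO radical at the secondary C10 terminus, anti to the angular methyl, to give the N‑alkoxyphthalimide 4β-hydroxy-10α-(phthalimidooxy)-trans-dauc-8-en-6α-yl 3-methylbutanoate F4. N–O cleavage with Mo(CO)6, Et3N in MeCN–H2O at 80 °C gives the allylic alcohol 4β,10α-dihydroxy-trans-dauc-8-en-6α-yl 3-methylbutanoate F5. Hydroxyl‑directed epoxidation (VO(acac)2, t‑BuOOH, CH2Cl2, 0 °C) then gives the cis epoxy alcohol 12.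

2) The three‑component conjugate addition/aldol (step 1). The risks are sluggish or poorly anti‑selective aldol addition of the aluminium enolate and erosion of ee on the five‑membered enone. The fallback decouples the two events; it sets out from 1 and 2 and returns at 6. After the same Cu‑catalysed conjugate addition the enolate is trapped with TMSOTf and isolated as the silyl enol ether trimethyl({(3S)-3-methyl-3-[1-(trimethylsilyl)ethenyl]cyclopent-1-en-1-yl}oxy)silane F1. MeLi (THF, 0 °C) converts it into the lithium enolate lithium (3S)-3-methyl-3-[1-(trimethylsilyl)ethenyl]cyclopent-1-en-1-olate F2. Kinetic aldol addition of F2 to 3 at −78 °C (closed transition state, E‑enolate → anti) gives 6.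

3) The isopropyl addition (step 4). The risks are β‑hydride reduction of the hindered ketone by i‑PrMgCl, enolisation with C5 epimerisation, and retro‑aldol of the magnesium aldolate. The fallback sets out from 8 and returns at 9. Isopropenylmagnesium bromide (no β‑hydride transfer; LaCl3·2LiCl, THF, −30 °C) adds from the same α face to give the isopropenyl carbinol trans-dauca-9,11(12)-diene-4β,6α-diol F3. Hydroxyl‑directed hydrogenation ([Rh(nbd)(dppb)]BF4, H2, CH2Cl2) reduces only the 1,1‑disubstituted alkene allylic to the tertiary OH; the hindered ring alkene has no nearby directing hydroxyl and should survive. This gives 9.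

**Further compounds**
F1 | step 1 | trimethyl({(3S)-3-methyl-3-[1-(trimethylsilyl)ethenyl]cyclopent-1-en-1-yl}oxy)silane | C[Si](C)(C)OC1=C[C@](C(=C)[Si](C)(C)C)(C)CC1
F2 | step 1 | lithium (3S)-3-methyl-3-[1-(trimethylsilyl)ethenyl]cyclopent-1-en-1-olate | [Li]OC1=C[C@](C(=C)[Si](C)(C)C)(C)CC1
F3 | step 4 | trans-dauca-9,11(12)-diene-4β,6α-diol ((1R,4S,5S,6S); 1:1 at C8) | C1=CC(C)C[C@H](O)[C@@H]2[C@]1(C)CC[C@@]2(O)C(C)=C
F4 | step 6 | 4β-hydroxy-10α-(phthalimidooxy)-trans-dauc-8-en-6α-yl 3-methylbutanoate | O=C1c2ccccc2C(=O)N1O[C@@H]1C=C(C)C[C@H](OC(=O)CC(C)C)[C@@H]2[C@]1(C)CC[C@@]2(O)C(C)C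
F5 | step 6 | 4β,10α-dihydroxy-trans-dauc-8-en-6α-yl 3-methylbutanoate | O[C@@H]1C=C(C)C[C@H](OC(=O)CC(C)C)[C@@H]2[C@]1(C)CC[C@@]2(O)C(C)C
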